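**Plan**

Numbering used throughout: ring C1 (bears the heptenyl chain, C7=C8), C2 (bears C9H2OH), C3-OH, C4-OH, C5 (bears C10H2-C11H=C12(CH3)-C13O2H), C6-OH.
Retrosynthetic cuts: C11=C12 (Wittig), then the ring bond C3-C4 (reductive coupling of two formyl groups), then C5-C6 (vinylogous Mukaiyama-Michael addition), then C2-C9 and C1-C7 (Stille and Suzuki-Miyaura couplings on 3,4-dibromobutenolide).
Enabling feature: C3 and C4 are neighbouring secondary carbinol carbons, cis to each other, in a cyclohexene whose tetrasubstituted C1=C2 bond holds C3 and C6 on the same side. Opened at this glycol bond, the ring is a 1,6-dialdehyde (C3 dienal, C4 alkanal) already folded for closure.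
Forward: a butenolide (O-C3(=O)-C2=C1-C6) serves as a temporary ring that fixes the C1=C2 geometry while C7 and C9 are attached and C6 is joined to C5. Hydride then opens it, the C1-C6 carbocycle (the only ring of the target) is closed in step 10, and the acid chain is completed last.
Stereochemistry: C5 and C6 come from the chiral imidazolidinone catalyst (step 5). C3 and C4 come from substrate control in step 10, where the samarium chelate gives the cis-diol and the C5 branch and allylic strain choose the face. C7=C8 comes from the boronic acid and C11=C12 from the stabilised ylide.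

Key step: step 10

Remark: 1, 2, 4, 8, 17 and the imidazolidinone catalyst are taken as catalogue chemicals (1 is otherwise one NaBH4 reduction away from mucobromic acid). TES = triethylsilyl, TBDPS = tert-butyldiphenylsilyl, TIPS = triisopropylsilyl.

**Step 1**
Reactants: 1 3,4-dibromofuran-2(5H)-one; 2 (E)-hept-1-en-1-ylboronic acid
Product: 3 3-bromo-4-[(E)-hept-1-en-1-yl]furan-2(5H)-one
Conditions: PdCl2(MeCN)2 (5 mol %), AsPh3 (20 mol %), Ag2O (3 equiv), THF, 65 °C
Reagents that add atoms: none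
Why: Suzuki-Miyaura coupling in which zerovalent palladium inserts faster into the C4-Br bond (the beta-carbon of the unsaturated lactone, future C1) than into the C3-Br bond, and the E geometry of the boronic acid is retained.

**Step 2**
Reactants: 3 3-bromo-4-[(E)-hept-1-en-1-yl]furan-2(5H)-one; 4 (tributylstannyl)methanol
Product: 5 4-[(E)-hept-1-en-1-yl]-3-(hydroxymethyl)furan-2(5H)-one
Conditions: Pd(PPh3)4 (10 mol %), 1,4-dioxane, 100 °C
Reagents that add atoms: none
Why: Stille coupling of the remaining alpha-bromide with the hydroxymethyl stannane, a standard hydroxymethylation of alkenyl halides, in which the lactone ring fixes the geometry of the now tetrasubstituted C1=C2 bond.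

**Step 3**
Reactants: 5 4-[(E)-hept-1-en-1-yl]-3-(hydroxymethyl)furan-2(5H)-one
Product: 6 3-{[(tert-butyldiphenylsilyl)oxy]methyl}-4-[(E)-hept-1-en-1-yl]furan-2(5H)-one
Conditions: t-BuPh2SiCl, imidazole, CH2Cl2, 0 °C to rt
Reagents that add atoms: tert-butyl(chloro)diphenylsilane CC(C)(C)[Si](Cl)(c1ccccc1)c1ccccc1
Why: Routine silylation of a primary allylic alcohol, with the acid-stable TBDPS group chosen so that it outlasts steps 5, 6 and 11.

**Step 4**
Reactants: 6 3-{[(tert-butyldiphenylsilyl)oxy]methyl}-4-[(E)-hept-1-en-1-yl]furan-2(5H)-one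
Product: 7 3-{[(tert-butyldiphenylsilyl)oxy]methyl}-4-[(E)-hept-1-en-1-yl]-2-[(triisopropylsilyl)oxy]furan
Conditions: i-Pr3SiOTf, Et3N, CH2Cl2, 0 °C
Reagents that add atoms: triisopropylsilyl trifluoromethanesulfonate CC(C)[Si](C(C)C)(C(C)C)OS(=O)(=O)C(F)(F)F
Why: Soft enolisation of the butenolide at its gamma-CH2 (C6) with O-silylation gives the aromatic 2-silyloxyfuran, the usual nucleophile of vinylogous Mukaiyama reactions.

**Step 5**
Reactants: 7 3-{[(tert-butyldiphenylsilyl)oxy]methyl}-4-[(E)-hept-1-en-1-yl]-2-[(triisopropylsilyl)oxy]furan; 8 ethyl (E)-4-oxobut-2-enoate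
Product: 9 ethyl (2R)-2-[(2S)-4-{[(tert-butyldiphenylsilyl)oxy]methyl}-3-[(E)-hept-1-en-1-yl]-5-oxo-2,5-dihydrofuran-2-yl]-4-oxobutanoate (C5 R, C6 S)
Conditions: (2S,5S)-5-benzyl-2-tert-butyl-3-methylimidazolidin-4-one trifluoroacetate (20 mol %), H2O (2 equiv), THF, -10 °C
Reagents that add atoms: none
Why: Iminium-catalysed vinylogous Mukaiyama-Michael addition in which the E-iminium ion of 8 is attacked at the carbon beta to the iminium (C5) from the face left open by the benzyl and tert-butyl groups, which sets C5 (R), while the furan reacts at its free alpha-carbon through the open synclinal arrangement usual for 2-silyloxyfurans, which sets C6 (S), and water takes up the silyl group.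

**Step 6**
Reactants: 9 ethyl (2R)-2-[(2S)-4-{[(tert-butyldiphenylsilyl)oxy]methyl}-3-[(E)-hept-1-en-1-yl]-5-oxo-2,5-dihydrofuran-2-yl]-4-oxobutanoate
Product: 10 ethyl (2R)-2-[(2S)-4-{[(tert-butyldiphenylsilyl)oxy]methyl}-3-[(E)-hept-1-en-1-yl]-5-oxo-2,5-dihydrofuran-2-yl]-4,4-dimethoxybutanoate
Conditions: HC(OMe)3, pyridinium p-toluenesulfonate (10 mol %), MeOH, 0 °C to rt
Reagents that add atoms: trimethyl orthoformate COC(OC)OC
Why: Acid-catalysed acetalisation with an orthoester masks the C11 aldehyde against hydride and SmI2 and touches neither stereocentre.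

**Step 7**
Reactants: 10 ethyl (2R)-2-[(2S)-4-{[(tert-butyldiphenylsilyl)oxy]methyl}-3-[(E)-hept-1-en-1-yl]-5-oxo-2,5-dihydrofuran-2-yl]-4,4-dimethoxybutanoate
Product: 11 (2S,3S,4E)-5-{[(tert-butyldiphenylsilyl)oxy]methyl}-2-(2,2-dimethoxyethyl)-4-[(E)-hept-1-en-1-yl]hex-4-ene-1,3,6-triol (C3H2OH cis to C6 across C1=C2; C5 is now labelled S only because the CIP ranking changes)
Conditions: i-Bu2AlH (7 equiv), CH2Cl2, -78 to 0 °C; aq. potassium sodium tartrate
Reagents that add atoms: none
Why: Exhaustive 1,2-reduction of lactone and ester, the standard opening of a butenolide to a (Z)-2-ene-1,4-diol, frees C3 and C4 as primary carbinols and C6 as a secondary alcohol while the alkene geometry is carried over from the ring.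

**Step 8**
Reactants: 11 (2S,3S,4E)-5-{[(tert-butyldiphenylsilyl)oxy]methyl}-2-(2,2-dimethoxyethyl)-4-[(E)-hept-1-en-1-yl]hex-4-ene-1,3,6-triol
Product: 12 1,3,6-tris(triethylsilyl) ether of 11 (C3-OTES, C4-OTES, C6-OTES)
Conditions: Et3SiCl (4 equiv), imidazole, 4-(dimethylamino)pyridine (10 mol %), DMF, 0 °C to rt
Reagents that add atoms: chlorotriethylsilane CC[Si](Cl)(CC)CC
Why: Routine per-silylation under conditions without a Lewis acid, to which the dimethyl acetal is inert, prepares the selective oxidation.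

**Step 9**
Reactants: 12 1,3,6-tris(triethylsilyl) ether of 11
Product: 13 (2Z,4S,5R)-2-{[(tert-butyldiphenylsilyl)oxy]methyl}-5-(2,2-dimethoxyethyl)-3-[(E)-hept-1-en-1-yl]-4-[(triethylsilyl)oxy]hex-2-enedial (C3 and C4 formyl groups; used crude)
Conditions: (COCl)2 (5 equiv), DMSO (10 equiv), CH2Cl2, -78 to -40 °C; Et3N, -78 to 0 °C
Reagents that add atoms: none
Why: Swern oxidation applied directly to silyl ethers, a known selectivity in which the chlorodimethylsulfonium ion attacks only the unhindered primary TES ethers and turns them into aldehydes, while the secondary TES ether, the TBDPS ether and the acetal stay.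

**Step 10**
Reactants: 13 (2Z,4S,5R)-2-{[(tert-butyldiphenylsilyl)oxy]methyl}-5-(2,2-dimethoxyethyl)-3-[(E)-hept-1-en-1-yl]-4-[(triethylsilyl)oxy]hex-2-enedial
Product: 14 (1R,2S,3S,4S)-6-{[(tert-butyldiphenylsilyl)oxy]methyl}-3-(2,2-dimethoxyethyl)-5-[(E)-hept-1-en-1-yl]-4-[(triethylsilyl)oxy]cyclohex-5-ene-1,2-diol (C3 R, C4 S, C5 S by CIP ranking, C6 S; C3-OH and C4-OH cis, C4-OH trans to the C5 branch)
Conditions: SmI2 (4 equiv, 0.1 M in THF), t-BuOH (3 equiv), THF, -78 to -20 °C; aq. NaHCO3
Reagents that add atoms: none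
Why: SmI2 (divalent samarium) reduces the more easily reduced C3 dienal to a ketyl whose trivalent samarium also binds the C4 formyl oxygen, the C3-C4 bond forms inside this chelate, a second equivalent of SmI2 delivers the second electron, and t-BuOH and the work-up protonate the cyclic samarium diolate. The closest known reaction type is the SmI2-mediated intramolecular pinacol coupling of 1,6-dialdehydes, which gives cis-cyclohexane-1,2-diols. The C1-C6 carbocycle closes in the 6-exo-trig mode (attack of C3 on the carbon of C4=O), helped by the Z C1=C2 bond that already holds C3 and C6 on one side. The samarium bridge between the two oxygens makes the C3 and C4 hydroxyls cis; C4 (S) is set by the C5 branch, which lies equatorial in the half-chair transition state and places the C4-O bond equatorial and anti to it; C3 (R) follows because allylic 1,2-strain with the C9 silyloxymethyl group drives the C3-O bond, like the C6-OTES bond, into a pseudoaxial position. The step needs coupling at the carbonyl carbon C3 and not at C8 of the delocalised ketyl, no loss of the C6 silyloxy group and no plain reduction of either aldehyde. Chelation, the low temperature, the poor leaving-group ability of a silyloxide and the masking of the enoate side chain as an acetal (so that no ketyl-alkene closure can compete) secure this.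

**Step 11**
Reactants: 14 (1R,2S,3S,4S)-6-{[(tert-butyldiphenylsilyl)oxy]methyl}-3-(2,2-dimethoxyethyl)-5-[(E)-hept-1-en-1-yl]-4-[(triethylsilyl)oxy]cyclohex-5-ene-1,2-diol
Product: 16 2-[(1R,2S,5R,6S)-4-{[(tert-butyldiphenylsilyl)oxy]methyl}-3-[(E)-hept-1-en-1-yl]-2,5,6-tris[(triethylsilyl)oxy]cyclohex-3-en-1-yl]acetaldehyde, via methoxyalkyl-lutidinium triflate 15 (not isolated)
Conditions: Et3SiOTf (6 equiv), 2,6-lutidine (9 equiv), CH2Cl2, 0 °C; then H2O, rt
Reagents that add atoms: triethylsilyl trifluoromethanesulfonate CC[Si](CC)(CC)OS(=O)(=O)C(F)(F)F; water O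
Why: The silyl triflate/2,6-lutidine pair silylates both new hydroxyls and turns the dimethyl acetal into a methoxyalkyl-lutidinium salt that water hydrolyses to the aldehyde, a known weakly basic acetal cleavage that spares silyl ethers and the allylic C-O bonds.

**Step 12**
Reactants: 16 2-[(1R,2S,5R,6S)-4-{[(tert-butyldiphenylsilyl)oxy]methyl}-3-[(E)-hept-1-en-1-yl]-2,5,6-tris[(triethylsilyl)oxy]cyclohex-3-en-1-yl]acetaldehyde; 17 ethyl 2-(triphenylphosphoranylidene)propanoate
Product: 18 ethyl (2E)-4-[(1R,2S,5R,6S)-4-{[(tert-butyldiphenylsilyl)oxy]methyl}-3-[(E)-hept-1-en-1-yl]-2,5,6-tris[(triethylsilyl)oxy]cyclohex-3-en-1-yl]-2-methylbut-2-enoate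
Conditions: toluene, 60 °C
Reagents that add atoms: none
Why: Wittig olefination of an unhindered aldehyde with a stabilised alpha-methyl ylide, which reliably places the ester trans to the chain and so gives the E trisubstituted C11=C12 bond.

**Step 13**
Reactants: 18 ethyl (2E)-4-[(1R,2S,5R,6S)-4-{[(tert-butyldiphenylsilyl)oxy]methyl}-3-[(E)-hept-1-en-1-yl]-2,5,6-tris[(triethylsilyl)oxy]cyclohex-3-en-1-yl]-2-methylbut-2-enoate
Product: 19 ethyl (2E)-4-[(1R,2S,5R,6S)-3-[(E)-hept-1-en-1-yl]-2,5,6-trihydroxy-4-(hydroxymethyl)cyclohex-3-en-1-yl]-2-methylbut-2-enoate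
Conditions: n-Bu4NF (6 equiv), AcOH (6 equiv), THF, 0 °C to rt
Reagents that add atoms: none
Why: Fluoride-mediated desilylation, buffered with acetic acid, removes the three TES groups and the TBDPS group without harm to the ester, the diene or the allylic alcohols.

**Step 14**
Reactants: 19 ethyl (2E)-4-[(1R,2S,5R,6S)-3-[(E)-hept-1-en-1-yl]-2,5,6-trihydroxy-4-(hydroxymethyl)cyclohex-3-en-1-yl]-2-methylbut-2-enoate
Product: 21 pestallic acid P, via lithium carboxylate 20 (not isolated)
Conditions: LiOH (5 equiv), THF/H2O, 0 °C to rt; then 1 M HCl to pH 4, 0 °C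
Reagents that add atoms: lithium hydroxide [Li+].[OH-]
Why: Saponification of the conjugated ethyl ester followed by careful acidification, in which no stereocentre lies alpha to the carboxyl group so that none can epimerise.

**Compound list**

1 | 3,4-dibromofuran-2(5H)-one | O=C1OCC(Br)=C1Br | starting material
2 | (E)-hept-1-en-1-ylboronic acid | CCCCC/C=C/B(O)O | starting material
3 | 3-bromo-4-[(E)-hept-1-en-1-yl]furan-2(5H)-one | CCCCC/C=C/C1=C(Br)C(=O)OC1 | intermediate
4 | (tributylstannyl)methanol | CCCC[Sn](CCCC)(CCCC)CO | starting material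
5 | 4-[(E)-hept-1-en-1-yl]-3-(hydroxymethyl)furan-2(5H)-one | CCCCC/C=C/C1=C(CO)C(=O)OC1 | intermediate
6 | 3-{[(tert-butyldiphenylsilyl)oxy]methyl}-4-[(E)-hept-1-en-1-yl]furan-2(5H)-one | CCCCC/C=C/C1=C(CO[Si](c2ccccc2)(c2ccccc2)C(C)(C)C)C(=O)OC1 | intermediate
7 | 3-{[(tert-butyldiphenylsilyl)oxy]methyl}-4-[(E)-hept-1-en-1-yl]-2-[(triisopropylsilyl)oxy]furan | CCCCC/C=C/c1coc(O[Si](C(C)C)(C(C)C)C(C)C)c1CO[Si](c1ccccc1)(c1ccccc1)C(C)(C)C | intermediate
8 | ethyl (E)-4-oxobut-2-enoate | CCOC(=O)/C=C/C=O | starting material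
9 | ethyl (2R)-2-[(2S)-4-{[(tert-butyldiphenylsilyl)oxy]methyl}-3-[(E)-hept-1-en-1-yl]-5-oxo-2,5-dihydrofuran-2-yl]-4-oxobutanoate | CCCCC/C=C/C1=C(CO[Si](c2ccccc2)(c2ccccc2)C(C)(C)C)C(=O)O[C@H]1[C@@H](CC=O)C(=O)OCC | intermediate
10 | ethyl (2R)-2-[(2S)-4-{[(tert-butyldiphenylsilyl)oxy]methyl}-3-[(E)-hept-1-en-1-yl]-5-oxo-2,5-dihydrofuran-2-yl]-4,4-dimethoxybutanoate | CCCCC/C=C/C1=C(CO[Si](c2ccccc2)(c2ccccc2)C(C)(C)C)C(=O)O[C@H]1[C@@H](CC(OC)OC)C(=O)OCC | intermediate
11 | (2S,3S,4E)-5-{[(tert-butyldiphenylsilyl)oxy]methyl}-2-(2,2-dimethoxyethyl)-4-[(E)-hept-1-en-1-yl]hex-4-ene-1,3,6-triol | CCCCC/C=C/C(=C(\CO[Si](c1ccccc1)(c1ccccc1)C(C)(C)C)CO)[C@@H](O)[C@@H](CC(OC)OC)CO | intermediate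
12 | 1,3,6-tris(triethylsilyl) ether of 11 | CCCCC/C=C/C(=C(\CO[Si](c1ccccc1)(c1ccccc1)C(C)(C)C)CO[Si](CC)(CC)CC)[C@@H](O[Si](CC)(CC)CC)[C@@H](CC(OC)OC)CO[Si](CC)(CC)CC | intermediate
13 | (2Z,4S,5R)-2-{[(tert-butyldiphenylsilyl)oxy]methyl}-5-(2,2-dimethoxyethyl)-3-[(E)-hept-1-en-1-yl]-4-[(triethylsilyl)oxy]hex-2-enedial | CCCCC/C=C/C(=C(\CO[Si](c1ccccc1)(c1ccccc1)C(C)(C)C)C=O)[C@@H](O[Si](CC)(CC)CC)[C@@H](CC(OC)OC)C=O | intermediate
14 | (1R,2S,3S,4S)-6-{[(tert-butyldiphenylsilyl)oxy]methyl}-3-(2,2-dimethoxyethyl)-5-[(E)-hept-1-en-1-yl]-4-[(triethylsilyl)oxy]cyclohex-5-ene-1,2-diol | CCCCC/C=C/C1=C(CO[Si](c2ccccc2)(c2ccccc2)C(C)(C)C)[C@@H](O)[C@@H](O)[C@H](CC(OC)OC)[C@@H]1O[Si](CC)(CC)CC | intermediate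
15 | 1-(1-methoxy-2-{C3,C4,C6-tris-OTES, C9-OTBDPS cyclohexenyl}ethyl)-2,6-dimethylpyridinium triflate (C11 unassigned) | CCCCC/C=C/C1=C(CO[Si](c2ccccc2)(c2ccccc2)C(C)(C)C)[C@@H](O[Si](CC)(CC)CC)[C@@H](O[Si](CC)(CC)CC)[C@H](CC(OC)[n+]2c(C)cccc2C)[C@@H]1O[Si](CC)(CC)CC.[O-]S(=O)(=O)C(F)(F)F | intermediate
16 | 2-[(1R,2S,5R,6S)-4-{[(tert-butyldiphenylsilyl)oxy]methyl}-3-[(E)-hept-1-en-1-yl]-2,5,6-tris[(triethylsilyl)oxy]cyclohex-3-en-1-yl]acetaldehyde | CCCCC/C=C/C1=C(CO[Si](c2ccccc2)(c2ccccc2)C(C)(C)C)[C@@H](O[Si](CC)(CC)CC)[C@@H](O[Si](CC)(CC)CC)[C@H](CC=O)[C@@H]1O[Si](CC)(CC)CC | intermediate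
17 | ethyl 2-(triphenylphosphoranylidene)propanoate | CCOC(=O)C(C)=P(c1ccccc1)(c1ccccc1)c1ccccc1 | starting material
18 | ethyl (2E)-4-[(1R,2S,5R,6S)-4-{[(tert-butyldiphenylsilyl)oxy]methyl}-3-[(E)-hept-1-en-1-yl]-2,5,6-tris[(triethylsilyl)oxy]cyclohex-3-en-1-yl]-2-methylbut-2-enoate | CCCCC/C=C/C1=C(CO[Si](c2ccccc2)(c2ccccc2)C(C)(C)C)[C@@H](O[Si](CC)(CC)CC)[C@@H](O[Si](CC)(CC)CC)[C@H](C/C=C(\C)C(=O)OCC)[C@@H]1O[Si](CC)(CC)CC | intermediate
19 | ethyl (2E)-4-[(1R,2S,5R,6S)-3-[(E)-hept-1-en-1-yl]-2,5,6-trihydroxy-4-(hydroxymethyl)cyclohex-3-en-1-yl]-2-methylbut-2-enoate | CCCCC/C=C/C1=C(CO)[C@@H](O)[C@@H](O)[C@H](C/C=C(\C)C(=O)OCC)[C@@H]1O | intermediate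
20 | lithium salt of pestallic acid P | CCCCC/C=C/C1=C(CO)[C@@H](O)[C@@H](O)[C@H](C/C=C(\C)C(=O)[O-])[C@@H]1O.[Li+] | intermediate
21 | pestallic acid P, (2E)-4-[(1R,2S,5R,6S)-3-[(E)-hept-1-en-1-yl]-2,5,6-trihydroxy-4-(hydroxymethyl)cyclohex-3-en-1-yl]-2-methylbut-2-enoic acid | CCCCC/C=C/C1=C(CO)[C@@H](O)[C@@H](O)[C@H](C/C=C(\C)C(=O)O)[C@@H]1O | target

**Count and risks**

Total step count: 14. Longest linear sequence: 14 steps (1 to 21).

**Step 10.** After electron transfer the spin of the ketyl is spread over C3, C1 and C8. Bond formation at C8, expulsion of the C6 silyloxide after a second electron transfer, or simple reduction of the formyl groups may therefore outrun the C3-C4 closure, and the face selectivity may erode.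
- The fallback closes the same bond without a reductant and sets C3 in a separate hydride step. It sets out from 13.
- A carbene made from 2-mesityl-6,7-dihydro-5H-pyrrolo[2,1-c][1,2,4]triazol-2-ium chloride and DBU (THF, rt) should bring about an intramolecular benzoin reaction.
- The two possible acyloins should equilibrate through their common enediol to the conjugated isomer with the ketone at C3, the alpha-hydroxy dienone F1. In it the C4 hydroxyl rests equatorial and trans to the C5 branch.
- LiBH(s-Bu)3 (THF, -78 °C) should then attack C3 along the equatorial trajectory, from the face opposite to the C4 oxygen. This should give the pseudoaxial C3 alcohol, which is 14, where the route is rejoined.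

**Step 5.** The alkenyl group flanks the reacting furan carbon, so the addition may be slow and the control at C6 may erode, while C5 stays under catalyst control.
- The fallback sets C6 by a reagent-controlled ketone reduction instead of in the C-C bond formation. The material is taken through steps 6 and 7 as it is, and the fallback sets out from 11.
- Et3SiCl (2.1 equiv), imidazole, CH2Cl2, -40 °C should silylate only the two primary hydroxyls and give the C3,C4-bis(triethylsilyl) ether F2.
- MnO2 (CH2Cl2, rt) should oxidise the allylic C6 carbinol to the cross-conjugated C6 ketone F3, which removes the faulty centre.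
- Corey-Bakshi-Shibata reduction with tetrahydro-1-methyl-3,3-diphenyl-1H,3H-pyrrolo[1,2-c][1,3,2]oxazaborole (enantiomer chosen for the required C6 configuration) and BH3·SMe2 (THF, -30 °C) should give the (6S)-alcohol F4, with the dienyl group acting as the large substituent.
- Et3SiCl and imidazole in DMF then give 12, where the route is rejoined.

**Step 7.** The reduction may stall at the lactol stage. Loss of water from the lactol would aromatise the five-membered ring to a furan and erase C6.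
- The fallback opens the lactone by aminolysis instead of by hydride. It sets out from 10.
- MeNH(OMe)·HCl and AlMe3 (CH2Cl2, 0 °C to rt) should open the butenolide and convert the ethyl ester at the same time, giving the hydroxy bis(N-methoxy-N-methylamide) F5.
- F5 is silylated without delay (Et3SiCl, imidazole, DMF) to forestall relactonisation and gives the C6 triethylsilyl ether F6.
- i-Bu2AlH (2.5 equiv, THF, -78 °C) should reduce both amides to formyl groups and deliver 13 directly, so that 11, 12 and the Swern step are by-passed.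

**Further compounds**

F1 | step 10 | alpha-hydroxy dienone: C3 ketone, (4S)-OH, C6-OTES, C9-OTBDPS, C11 dimethyl acetal | CCCCC/C=C/C1=C(CO[Si](c2ccccc2)(c2ccccc2)C(C)(C)C)C(=O)[C@@H](O)[C@H](CC(OC)OC)[C@@H]1O[Si](CC)(CC)CC
F2 | step 5 | C3,C4-bis(triethylsilyl) ether of the open-chain triol, C6-OH free, C6 unassigned | CCCCC/C=C/C(=C(\CO[Si](c1ccccc1)(c1ccccc1)C(C)(C)C)CO[Si](CC)(CC)CC)C(O)[C@@H](CC(OC)OC)CO[Si](CC)(CC)CC
F3 | step 5 | cross-conjugated C6 ketone of F2 | CCCCC/C=C/C(=C(\CO[Si](c1ccccc1)(c1ccccc1)C(C)(C)C)CO[Si](CC)(CC)CC)C(=O)[C@@H](CC(OC)OC)CO[Si](CC)(CC)CC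
F4 | step 5 | (6S)-alcohol, C3,C4-bis(triethylsilyl) ether | CCCCC/C=C/C(=C(\CO[Si](c1ccccc1)(c1ccccc1)C(C)(C)C)CO[Si](CC)(CC)CC)[C@@H](O)[C@@H](CC(OC)OC)CO[Si](CC)(CC)CC
F5 | step 7 | hydroxy bis(N-methoxy-N-methylamide) at C3 and C4, C6-OH free | CCCCC/C=C/C(=C(\CO[Si](c1ccccc1)(c1ccccc1)C(C)(C)C)C(=O)N(C)OC)[C@@H](O)[C@@H](CC(OC)OC)C(=O)N(C)OC
F6 | step 7 | C6 triethylsilyl ether of F5 | CCCCC/C=C/C(=C(\CO[Si](c1ccccc1)(c1ccccc1)C(C)(C)C)C(=O)N(C)OC)[C@@H](O[Si](CC)(CC)CC)[C@@H](CC(OC)OC)C(=O)N(C)OC
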